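**Retrosynthet­ic overview**
- The target comes from fluoride removal of three TBS ethers from an epoxy alcohol. The oxirane is the only ring and is closed in the penultimate step by hydroxyl-directed (vanadium) epoxidation of a C9 allylic alcohol, which sets C10 and C11.
- The C9–C10 bond and the C9 stereocentre come from a stereospecific 1,2-metallate (boron-to-carbon) rearrangement of the boronate complex formed from a (+)-sparteine-lithiated C9 carbamate and a C10 alkenyl boronate.
- The C5–C6 bond and the C5 stereocentre come from the same 1,2-shift with (−)-sparteine, between homoprenyl carbamate and a bifunctional alkenyl-Bpin/carbamate linchpin made from pent-3-yn-1-ol. The linchpin's carbamate later becomes the C9 carbenoid.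
- The C10–C16 alkenyl boronate comes from CuH α-hydroboration of a (Z)-enyne, which is made by a new propargylation of the prenol dianion (C12–C13 bond, Z-alkene).
- Four C4–C6 alcohols supply all 20 carbons.

Locants: main chain C1 (prenyl CH3) to C16 (allylic CH2OH); oxirane = C10–C11; C10′ = hydroxymethyl carbon.

Assumption: silyl, carbamoyl and boron reagents, s-BuLi and both sparteine enantiomers count as reagents/auxiliaries, and the four carbon building blocks and (+)-sparteine are taken as commercially available.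

**Step 1**
Reactants: 1 4-chlorobut-2-yn-1-ol
Product: 2 tert-butyl[(4-chlorobut-2-yn-1-yl)oxy]dimethylsilane
Conditions: TBSCl, imidazole, DMF, 0 °C → rt
Reagents that add atoms: tert-butyldimethylsilyl chloride, CC(C)(C)[Si](C)(C)Cl
Why: Imidazole-promoted O-silylation (silyl ether protection) of the primary alcohol is fast and leaves the propargylic chloride untouched.

**Step 2**
Reactants: 3 3-methylbut-2-en-1-ol (prenol); 2 tert-butyl[(4-chlorobut-2-yn-1-yl)oxy]dimethylsilane
Product: 6 (2Z)-1,8-bis[(tert-butyldimethylsilyl)oxy]-3-methyloct-2-en-6-yne, via dilithiated prenol 4 (not isolated), via lithium alkoxide 5 (not isolated)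
Conditions: n-BuLi (2.2 equiv), TMEDA, Et2O, 0 °C → rt; then 2, THF, −78 → −20 °C; then TBSCl, DMPU, −20 °C → rt
Reagents that add atoms: tert-butyldimethylsilyl chloride, CC(C)(C)[Si](C)(C)Cl
Why: Proposed new method: alkoxide-directed lithiation of prenol at the methyl group cis to CH2OLi gives the O–Li-chelated endo (Z) dianion 4, whose terminal carbanion (hard, least hindered, remote from the repelling alkoxide) displaces the primary propargylic chloride of 2 by direct SN2, so the C12–C13 bond forms with the Z-trisubstituted alkene already fixed, and the lithium alkoxide 5 is silylated in the same flask; closest known reaction type: alkylation of alkoxide-directed allylic dianions of unsaturated alcohols (n-BuLi/TMEDA, e.g. isoprenol and methallyl alcohol dianions) with primary alkyl halides, not shown for prenol with a propargylic electrophile or with in-flask silylation.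

**Step 3**
Reactants: 6 (2Z)-1,8-bis[(tert-butyldimethylsilyl)oxy]-3-methyloct-2-en-6-yne
Product: 7 (2Z,6Z)-1,8-bis[(tert-butyldimethylsilyl)oxy]-3-methyl-7-(4,4,5,5-tetramethyl-1,3,2-dioxaborolan-2-yl)octa-2,6-diene
Conditions: HBpin, CuCl (5 mol %), CF3Ar-Xantphos [4,5-bis(bis(3,5-bis(trifluoromethyl)phenyl)phosphino)-9,9-dimethylxanthene] (5 mol %), KOtBu (10 mol %), toluene, rt
Reagents that add atoms: pinacolborane, B1OC(C)(C)C(C)(C)O1
Why: In this copper hydride-catalysed alkyne hydroboration, syn-hydrocupration places Cu on the alkyne carbon next to the electron-withdrawing CH2OSi group and σ-bond metathesis with HBpin replaces Cu by B with retention, so B ends geminal to CH2OTBS and cis to H while the trisubstituted alkene is inert.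

**Step 4**
Reactants: 8 4-methylpent-3-en-1-ol
Product: 9 4-methylpent-3-en-1-yl N,N-diisopropylcarbamate
Conditions: iPr2NCOCl, Et3N, CH2Cl2, reflux
Reagents that add atoms: N,N-diisopropylcarbamoyl chloride, CC(C)N(C(C)C)C(Cl)=O
Why: O-Carbamoylation (acylation) of the primary alcohol gives the hindered Hoppe carbamate needed for directed α-lithiation.

**Step 5**
Reactants: 10 pent-3-yn-1-ol
Product: 11 pent-3-yn-1-yl N,N-diisopropylcarbamate
Conditions: iPr2NCOCl, Et3N, CH2Cl2, reflux
Reagents that add atoms: N,N-diisopropylcarbamoyl chloride, CC(C)N(C(C)C)C(Cl)=O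
Why: The same O-carbamoylation works here because the internal alkyne is inert to the acylating conditions.

**Step 6**
Reactants: 11 pent-3-yn-1-yl N,N-diisopropylcarbamate
Product: 12 (3Z)-4-(4,4,5,5-tetramethyl-1,3,2-dioxaborolan-2-yl)pent-3-en-1-yl N,N-diisopropylcarbamate
Conditions: B2pin2, CuCl (5 mol %), IMes·HCl (5 mol %), NaOtBu (12 mol %), MeOH (2 equiv), THF, rt
Reagents that add atoms: bis(pinacolato)diboron, CC1(C)OB(OC1(C)C)B1OC(C)(C)C(C)(C)O1
Why: In this copper-catalysed borylcupration/protonation (formal syn-hydroboration), Cu adds to the alkyne carbon nearer the oxygenated chain and boron to the less hindered methyl terminus, giving B cis to H (any minor regioisomer is removed by chromatography).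

**Step 7**
Reactants: 9 4-methylpent-3-en-1-yl N,N-diisopropylcarbamate; 12 (3Z)-4-(4,4,5,5-tetramethyl-1,3,2-dioxaborolan-2-yl)pent-3-en-1-yl N,N-diisopropylcarbamate
Product: 16 (3E,5R)-5-hydroxy-4,8-dimethylnona-3,7-dien-1-yl N,N-diisopropylcarbamate, via lithiated carbamate 13 (not isolated), via boronate complex 14 (not isolated), via allylic boronic ester 15 (not isolated)
Conditions: 9 (1.3 equiv), s-BuLi, (−)-sparteine, Et2O, −78 °C; 12, −78 °C; MgBr2·OEt2, reflux; then H2O2, aq NaOH, THF, 0 °C → rt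
Reagents that add atoms: hydrogen peroxide, OO
Why: In this Hoppe–Aggarwal lithiation–borylation, s-BuLi/(−)-sparteine removes the pro-S proton to give (S)-13, the boron of 12 is attacked with retention, and in 14 the alkenyl group shifts from B to C anti to the departing carbamate (stereospecific 1,2-metallate rearrangement with inversion, alkene geometry retained), so stereoretentive oxidation of 15 gives the (5R)-allylic alcohol with the (E)-C6=C7 bond, the remote carbamate of 12 being inert throughout.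

**Step 8**
Reactants: 16 (3E,5R)-5-hydroxy-4,8-dimethylnona-3,7-dien-1-yl N,N-diisopropylcarbamate
Product: 17 (3E,5R)-5-[(tert-butyldimethylsilyl)oxy]-4,8-dimethylnona-3,7-dien-1-yl N,N-diisopropylcarbamate
Conditions: TBSCl, imidazole, DMF, rt
Reagents that add atoms: tert-butyldimethylsilyl chloride, CC(C)(C)[Si](C)(C)Cl
Why: Standard silyl ether protection of the secondary allylic alcohol ensures that the C5 oxygen neither quenches s-BuLi nor directs the later epoxidation.

**Step 9**
Reactants: 17 (3E,5R)-5-[(tert-butyldimethylsilyl)oxy]-4,8-dimethylnona-3,7-dien-1-yl N,N-diisopropylcarbamate; 7 (2Z,6Z)-1,8-bis[(tert-butyldimethylsilyl)oxy]-3-methyl-7-(4,4,5,5-tetramethyl-1,3,2-dioxaborolan-2-yl)octa-2,6-diene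
Product: 21 (2Z,6E,8S,10E,12R)-1,12-bis[(tert-butyldimethylsilyl)oxy]-7-{[(tert-butyldimethylsilyl)oxy]methyl}-3,11,15-trimethylhexadeca-2,6,10,14-tetraen-8-ol, via lithiated carbamate 18 (not isolated), via boronate complex 19 (not isolated), via allylic boronic ester 20 (not isolated)
Conditions: 17 (1.2 equiv), s-BuLi, (+)-sparteine, Et2O, −78 °C; 7, −78 °C; MgBr2·OEt2, reflux; then H2O2, aq NaOH, THF, 0 °C → rt
Reagents that add atoms: hydrogen peroxide, OO
Why: In this second lithiation–borylation, (+)-sparteine directs removal of the pro-R proton to give (R)-18, borylation proceeds with retention and the invertive 1,2-metallate rearrangement of the alkenyl group in 19 forges C9–C10, so stereoretentive oxidation of 20 gives the (S)-C9 carbinol with the C10=C11 geometry of 7 carried over (the silyloxy group is too poor a leaving group for β-elimination from the boronate).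

**Step 10**
Reactants: 21 (2Z,6E,8S,10E,12R)-1,12-bis[(tert-butyldimethylsilyl)oxy]-7-{[(tert-butyldimethylsilyl)oxy]methyl}-3,11,15-trimethylhexadeca-2,6,10,14-tetraen-8-ol
Product: 22 (1S,3E,5R)-5-[(tert-butyldimethylsilyl)oxy]-1-[(2S,3S)-2-{[(tert-butyldimethylsilyl)oxy]methyl}-3-[(3Z)-5-[(tert-butyldimethylsilyl)oxy]-3-methylpent-3-en-1-yl]oxiran-2-yl]-4,8-dimethylnona-3,7-dien-1-ol
Conditions: VO(acac)2 (5 mol %), TBHP (1.3 equiv, decane), CH2Cl2, 0 °C → rt
Reagents that add atoms: tert-butyl hydroperoxide, CC(C)(C)OO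
Why: In this vanadium-catalysed hydroxyl-directed epoxidation only the C10=C11 alkene carries a free allylic OH, and A(1,2) strain between the C8 chain and the geminal CH2OTBS group in the vanadate transition state enforces the erythro product, setting C10 and C11 as (S,S) from (S)-C9 while the stereospecific syn oxygen transfer keeps CH2O and C12 cis.

**Step 11**
Reactants: 22 (1S,3E,5R)-5-[(tert-butyldimethylsilyl)oxy]-1-[(2S,3S)-2-{[(tert-butyldimethylsilyl)oxy]methyl}-3-[(3Z)-5-[(tert-butyldimethylsilyl)oxy]-3-methylpent-3-en-1-yl]oxiran-2-yl]-4,8-dimethylnona-3,7-dien-1-ol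
Product: 23 (2Z)-5-[(2S,3S)-3-[(1S,3E,5R)-1,5-dihydroxy-4,8-dimethylnona-3,7-dien-1-yl]-3-(hydroxymethyl)oxiran-2-yl]-3-methylpent-2-en-1-ol
Conditions: TBAF, AcOH (1:1), THF, 0 °C → rt
Reagents that add atoms: none
Why: Fluoride-mediated desilylation removes all three TBS ethers, and buffering with AcOH keeps the 2,3-epoxy alcohol from Payne rearrangement, so no stereocentre is touched.

**Compound list**
1 | 4-chlorobut-2-yn-1-ol | OCC#CCCl | starting material
2 | tert-butyl[(4-chlorobut-2-yn-1-yl)oxy]dimethylsilane | CC(C)(C)[Si](C)(C)OCC#CCCl | intermediate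
3 | 3-methylbut-2-en-1-ol (prenol) | CC(C)=CCO | starting material
4 | lithium (2Z)-4-lithio-3-methylbut-2-en-1-olate (dilithiated prenol) | [Li]C/C(C)=C\CO[Li] | intermediate (not isolated)
5 | lithium (2Z)-8-[(tert-butyldimethylsilyl)oxy]-3-methyloct-2-en-6-yn-1-olate | CC(C)(C)[Si](C)(C)OCC#CCC/C(C)=C\CO[Li] | intermediate (not isolated)
6 | (2Z)-1,8-bis[(tert-butyldimethylsilyl)oxy]-3-methyloct-2-en-6-yne | CC(C)(C)[Si](C)(C)OCC#CCC/C(C)=C\CO[Si](C)(C)C(C)(C)C | intermediate
7 | (2Z,6Z)-1,8-bis[(tert-butyldimethylsilyl)oxy]-3-methyl-7-(4,4,5,5-tetramethyl-1,3,2-dioxaborolan-2-yl)octa-2,6-diene (B geminal to CH2OTBS, cis to H) | CC(C)(C)[Si](C)(C)OC/C(B1OC(C)(C)C(C)(C)O1)=C\CC/C(C)=C\CO[Si](C)(C)C(C)(C)C | intermediate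
8 | 4-methylpent-3-en-1-ol | CC(C)=CCCO | starting material
9 | 4-methylpent-3-en-1-yl N,N-diisopropylcarbamate | CC(C)=CCCOC(=O)N(C(C)C)C(C)C | intermediate
10 | pent-3-yn-1-ol | CC#CCCO | starting material
11 | pent-3-yn-1-yl N,N-diisopropylcarbamate | CC#CCCOC(=O)N(C(C)C)C(C)C | intermediate
12 | (3Z)-4-(4,4,5,5-tetramethyl-1,3,2-dioxaborolan-2-yl)pent-3-en-1-yl N,N-diisopropylcarbamate (B cis to H) | C/C(B1OC(C)(C)C(C)(C)O1)=C\CCOC(=O)N(C(C)C)C(C)C | intermediate
13 | (1S)-1-lithio-4-methylpent-3-en-1-yl N,N-diisopropylcarbamate, (−)-sparteine complex (ligand omitted) | CC(C)=CC[C@H]([Li])OC(=O)N(C(C)C)C(C)C | intermediate (not isolated)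
14 | lithium [(1S)-1-(diisopropylcarbamoyloxy)-4-methylpent-3-en-1-yl][(2Z)-5-(diisopropylcarbamoyloxy)pent-2-en-2-yl](pinacolato)borate | CC(C)=CC[C@H]([B-]1(OC(C)(C)C(C)(C)O1)/C(C)=C/CCOC(=O)N(C(C)C)C(C)C)OC(=O)N(C(C)C)C(C)C.[Li+] | intermediate (not isolated)
15 | (3E,5R)-4,8-dimethyl-5-(4,4,5,5-tetramethyl-1,3,2-dioxaborolan-2-yl)nona-3,7-dien-1-yl N,N-diisopropylcarbamate | CC(C)=CC[C@@H](B1OC(C)(C)C(C)(C)O1)/C(C)=C/CCOC(=O)N(C(C)C)C(C)C | intermediate (not isolated)
16 | (3E,5R)-5-hydroxy-4,8-dimethylnona-3,7-dien-1-yl N,N-diisopropylcarbamate | CC(C)=CC[C@@H](O)/C(C)=C/CCOC(=O)N(C(C)C)C(C)C | intermediate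
17 | (3E,5R)-5-[(tert-butyldimethylsilyl)oxy]-4,8-dimethylnona-3,7-dien-1-yl N,N-diisopropylcarbamate | CC(C)=CC[C@@H](O[Si](C)(C)C(C)(C)C)/C(C)=C/CCOC(=O)N(C(C)C)C(C)C | intermediate
18 | (1R)-1-lithio derivative of 17 at the carbamate carbon (C9), (+)-sparteine complex (ligand omitted) | CC(C)=CC[C@@H](O[Si](C)(C)C(C)(C)C)/C(C)=C/C[C@@H]([Li])OC(=O)N(C(C)C)C(C)C | intermediate (not isolated)
19 | lithium boronate complex of 18 and 7 (tetracoordinate B bonded to C9, C10 and pinacolate) | CC(C)=CC[C@@H](O[Si](C)(C)C(C)(C)C)/C(C)=C/C[C@@H]([B-]1(OC(C)(C)C(C)(C)O1)/C(CO[Si](C)(C)C(C)(C)C)=C/CC/C(C)=C\CO[Si](C)(C)C(C)(C)C)OC(=O)N(C(C)C)C(C)C.[Li+] | intermediate (not isolated)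
20 | (S)-C9 allylic pinacol boronic ester (21 with Bpin in place of the C9 hydroxyl) | CC(C)=CC[C@@H](O[Si](C)(C)C(C)(C)C)/C(C)=C/C[C@H](B1OC(C)(C)C(C)(C)O1)/C(CO[Si](C)(C)C(C)(C)C)=C/CC/C(C)=C\CO[Si](C)(C)C(C)(C)C | intermediate (not isolated)
21 | (2Z,6E,8S,10E,12R)-1,12-bis[(tert-butyldimethylsilyl)oxy]-7-{[(tert-butyldimethylsilyl)oxy]methyl}-3,11,15-trimethylhexadeca-2,6,10,14-tetraen-8-ol | CC(C)=CC[C@@H](O[Si](C)(C)C(C)(C)C)/C(C)=C/C[C@H](O)/C(CO[Si](C)(C)C(C)(C)C)=C/CC/C(C)=C\CO[Si](C)(C)C(C)(C)C | intermediate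
22 | (1S,3E,5R)-5-[(tert-butyldimethylsilyl)oxy]-1-[(2S,3S)-2-{[(tert-butyldimethylsilyl)oxy]methyl}-3-[(3Z)-5-[(tert-butyldimethylsilyl)oxy]-3-methylpent-3-en-1-yl]oxiran-2-yl]-4,8-dimethylnona-3,7-dien-1-ol | CC(C)=CC[C@@H](O[Si](C)(C)C(C)(C)C)/C(C)=C/C[C@H](O)[C@]1(CO[Si](C)(C)C(C)(C)C)O[C@H]1CC/C(C)=C\CO[Si](C)(C)C(C)(C)C | intermediate
23 | (2Z)-5-[(2S,3S)-3-[(1S,3E,5R)-1,5-dihydroxy-4,8-dimethylnona-3,7-dien-1-yl]-3-(hydroxymethyl)oxiran-2-yl]-3-methylpent-2-en-1-ol (CNP0167574.1) | CC(C)=CC[C@@H](O)/C(C)=C/C[C@H](O)[C@]1(CO)O[C@H]1CC/C(C)=C\CO | target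

**Totals**
Total step count: 11.
Longest linear sequence: 7 steps (steps 5, 6, 7, 8, 9, 10, 11, from pent-3-yn-1-ol 10).

**Three steps most likely to fail**

Step 2 (the proposed new step). The dianion may attack 2 in an SN2′ sense (allene), alkylate at C2, or act as a base towards the propargylic chloride. The fallback uses known chemistry, sets out from 2 and comes back at 6. The dianion of methyl acetoacetate (NaH, then n-BuLi, THF, 0 °C) is alkylated at its terminal carbon by 2 to give the β-keto ester methyl 8-[(tert-butyldimethylsilyl)oxy]-3-oxooct-6-ynoate F1. Tf2O with aqueous Me4NOH gives the (E)-enol triflate methyl (2E)-8-[(tert-butyldimethylsilyl)oxy]-3-{[(trifluoromethyl)sulfonyl]oxy}oct-2-en-6-ynoate F2. Iron-catalysed coupling with MeMgBr (Fe(acac)3, THF/NMP, retention) gives methyl (2Z)-8-[(tert-butyldimethylsilyl)oxy]-3-methyloct-2-en-6-ynoate F3. DIBAL-H reduction gives (2Z)-8-[(tert-butyldimethylsilyl)oxy]-3-methyloct-2-en-6-yn-1-ol F4, and TBSCl/imidazole returns to 6.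

Step 3. With the bulky silyl ether the hydrocupration may give a mixture of regioisomers. The fallback sets out from 6 and comes back at 7. A molybdenum-catalysed syn-hydrostannation (Bu3SnH, Mo(CO)3(CNtBu)3, hydroquinone, THF, 60 °C), which places tin next to the oxygenated propargylic carbon, gives (2Z,6E)-1,8-bis[(tert-butyldimethylsilyl)oxy]-3-methyl-7-(tributylstannyl)octa-2,6-diene F5. Tin–lithium exchange (n-BuLi, THF, −78 °C) and trapping with i-PrOBpin, both with retention, return to 7.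

Step 9. The hindered boronate may add reversibly, lose silanolate from the boronate complex, or give a lower enantiomer ratio in the more functionalised setting. The fallback sets out from 17 and 7 and comes back at 21. LiAlH4 (THF, reflux) removes the carbamate from 17 to give (3E,5R)-5-[(tert-butyldimethylsilyl)oxy]-4,8-dimethylnona-3,7-dien-1-ol F6. Buffered Dess–Martin oxidation gives (3E,5R)-5-[(tert-butyldimethylsilyl)oxy]-4,8-dimethylnona-3,7-dienal F7, which is used crude. Iododeboronation of 7 (NaOH, I2, THF, retention) gives (2Z,6E)-1,8-bis[(tert-butyldimethylsilyl)oxy]-7-iodo-3-methylocta-2,6-diene F8. A catalytic asymmetric Nozaki–Hiyama–Kishi coupling of F7 with F8 (CrCl2/NiCl2 cat., chiral sulfonamide ligand, Mn, Cp2ZrCl2, MeCN), with the ligand enantiomer chosen for the (S)-carbinol, returns to 21.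

**Further compounds**
F1 | step 2 | methyl 8-[(tert-butyldimethylsilyl)oxy]-3-oxooct-6-ynoate | COC(=O)CC(=O)CCC#CCO[Si](C)(C)C(C)(C)C
F2 | step 2 | methyl (2E)-8-[(tert-butyldimethylsilyl)oxy]-3-{[(trifluoromethyl)sulfonyl]oxy}oct-2-en-6-ynoate | COC(=O)/C=C(/OS(=O)(=O)C(F)(F)F)CCC#CCO[Si](C)(C)C(C)(C)C
F3 | step 2 | methyl (2Z)-8-[(tert-butyldimethylsilyl)oxy]-3-methyloct-2-en-6-ynoate | COC(=O)/C=C(/C)CCC#CCO[Si](C)(C)C(C)(C)C
F4 | step 2 | (2Z)-8-[(tert-butyldimethylsilyl)oxy]-3-methyloct-2-en-6-yn-1-ol | CC(C)(C)[Si](C)(C)OCC#CCC/C(C)=C\CO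
F5 | step 3 | (2Z,6E)-1,8-bis[(tert-butyldimethylsilyl)oxy]-3-methyl-7-(tributylstannyl)octa-2,6-diene | CCCC[Sn](CCCC)(CCCC)/C(CO[Si](C)(C)C(C)(C)C)=C/CC/C(C)=C\CO[Si](C)(C)C(C)(C)C
F6 | step 9 | (3E,5R)-5-[(tert-butyldimethylsilyl)oxy]-4,8-dimethylnona-3,7-dien-1-ol | CC(C)=CC[C@@H](O[Si](C)(C)C(C)(C)C)/C(C)=C/CCO
F7 | step 9 | (3E,5R)-5-[(tert-butyldimethylsilyl)oxy]-4,8-dimethylnona-3,7-dienal | CC(C)=CC[C@@H](O[Si](C)(C)C(C)(C)C)/C(C)=C/CC=O
F8 | step 9 | (2Z,6E)-1,8-bis[(tert-butyldimethylsilyl)oxy]-7-iodo-3-methylocta-2,6-diene | CC(C)(C)[Si](C)(C)OC/C(I)=C\CC/C(C)=C\CO[Si](C)(C)C(C)(C)C
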